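**Retrosynthetic overview**
1. Target ⇐ acid removal of a catechol acetonide and a silyl ether, after catalyst-controlled hydrogenation of a C11=C12 E-alkene (sets C11).
2. Saturated ring (the only ring made; the arene is bought) ⇐ biomimetic 1,10-type cation–arene closure: an allyl cation at C4 is captured by arene carbon C10, trans to the C1 methyl. C4 is a linchpin: the C3–C4 bond (alkylzirconium + enal) and the C4–C10 bond are made in one flask.
3. Arene fragment ⇐ enantioselective aromatic Claisen rearrangement of the crotyl ether of methyl 2,3-dihydroxybenzoate (C9–C1 bond, C1 = R).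
4. Enal fragment ⇐ (R)-3-bromo-2-methylpropan-1-ol (C15 from the chiral pool) + allyl Grignard, then cross-metathesis with methacrolein.
5. Order of events: C1 (Claisen) → saturated ring with C4 (cation–arene closure) → C11 (hydrogenation); C15 is carried through unchanged.

Atom labels (serrulatane numbering): C1 = ring CH(CH3); C2, C3 = ring CH2; C4 = ring CH bearing the side chain; C5 = aromatic CH; C6 = C–CO2Me; C7, C8 = C–OH; C9, C10 = aromatic carbons bonded to C1 and C4; C11 = side-chain CH(CH3); C12–C14 = CH2; C15 = CH(CH3); C16 = CH2OH. The target is (1R,4S,11S,15S), with the C1 methyl and the C4 side chain trans.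

Assumption 1: the bromoborane of step 2 is used as the enantiomer that gives (R)-5 from this ester-bearing ether.
Assumption 2: the (S)-ligand of step 7 is written as the enantiomer that adds H2 to the alkene face giving 11S; the (R)-ligand is used if the correlation with E-tocotrienyl substrates turns out opposite.

**Route**

Step 1
Reactants: 1 methyl 2,3-dihydroxybenzoate; 2 (E)-but-2-en-1-ol
Product: 3 methyl 3-[(2E)-but-2-en-1-yloxy]-2-hydroxybenzoate
Conditions: PPh3, DIAD, THF, 0 °C to rt
Reagents that add atoms: none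
Why: Mitsunobu etherification; the 3-OH is the free, more acidic phenol (the 2-OH is hydrogen-bonded to the ester carbonyl), and SN2 displacement at the primary allylic carbon keeps the E geometry; no stereocentre is formed.

Step 2
Reactants: 3 methyl 3-[(2E)-but-2-en-1-yloxy]-2-hydroxybenzoate
Product: 5 methyl 4-[(2R)-but-3-en-2-yl]-2,3-dihydroxybenzoate, via aryloxyborane 4 (not isolated)
Conditions: trans-2-bromo-4,5-diphenyl-1,3-bis(4-methylbenzenesulfonyl)-1,3,2-diazaborolidine (1.5 equiv, as the single enantiomer that gives (R)-5), Et3N (1.5 equiv), CH2Cl2, −45 °C to rt; aqueous NaHCO3 work-up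
Reagents that add atoms: none
Why: enantioselective aromatic Claisen rearrangement ([3,3]-sigmatropic) as known for catechol mono-allyl ethers: boron binds the phenoxide and the ether oxygen in a rigid chelate, the only free ortho position (C9) takes the crotyl terminus, and the chair transition state of the E-ether in the C2-symmetric sulfonamide pocket sets C1 as R (about 85–95% ee expected; the minor enantiomer is removed later as a diastereomer).

Step 3
Reactants: 5 methyl 4-[(2R)-but-3-en-2-yl]-2,3-dihydroxybenzoate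
Product: 6 methyl 7-[(2R)-but-3-en-2-yl]-2,2-dimethyl-1,3-benzodioxole-4-carboxylate
Conditions: 2,2-dimethoxypropane, PPTS (cat.), toluene, reflux, 4 Å sieves
Reagents that add atoms: 2,2-dimethoxypropane, COC(C)(C)OC
Why: acid-catalysed transketalisation (acetonide formation) masks both phenols for the organometallic step; PPTS is too weak to cyclise the o-allylphenol, and C1 is untouched.

Step 4
Reactants: 7 (R)-3-bromo-2-methylpropan-1-ol; 8 allylmagnesium bromide
Product: 10 tert-butyldimethyl{[(2S)-2-methylhex-5-en-1-yl]oxy}silane, via magnesium alkoxide 9 (not isolated)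
Conditions: 8 (2.5 equiv), Li2CuCl4 (3 mol%), THF, −78 to 0 °C; then TBSCl (2 equiv), imidazole (0.2 equiv), DMF, rt
Reagents that add atoms: tert-butyldimethylsilyl chloride, CC(C)(C)[Si](C)(C)Cl
Why: copper-catalysed Grignard–alkyl bromide cross-coupling (Kochi type) on the magnesium alkoxide, then in-situ silylation; C15 comes unchanged from the chiral pool (the descriptor changes from R to S only because CH2Br becomes a carbon chain).

Step 5
Reactants: 10 tert-butyldimethyl{[(2S)-2-methylhex-5-en-1-yl]oxy}silane; 11 methacrolein (2-methylprop-2-enal)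
Product: 12 (2E,6S)-7-[(tert-butyldimethylsilyl)oxy]-2,6-dimethylhept-2-enal
Conditions: second-generation Hoveyda–Grubbs catalyst RuCl2(H2IMes)(=CH-C6H4-2-OiPr) (3 mol%), 11 (5 equiv), CH2Cl2, 40 °C
Reagents that add atoms: none
Why: olefin cross-metathesis of a terminal alkene with excess methacrolein gives the trisubstituted enal with E geometry (thermodynamic control, typically >20:1); the remote stereocentre is unaffected.

Step 6
Reactants: 6 methyl 7-[(2R)-but-3-en-2-yl]-2,2-dimethyl-1,3-benzodioxole-4-carboxylate; 12 (2E,6S)-7-[(tert-butyldimethylsilyl)oxy]-2,6-dimethylhept-2-enal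
Product: 15 methyl (6S,9R)-6-[(2E,6S)-7-[(tert-butyldimethylsilyl)oxy]-6-methylhept-2-en-2-yl]-2,2,9-trimethyl-6,7,8,9-tetrahydronaphtho[1,2-d][1,3]dioxole-4-carboxylate, via alkylzirconocene 13 (not isolated), via zirconium alkoxide 14 (not isolated)
Conditions: Cp2Zr(H)Cl (1.15 equiv), CH2Cl2, rt, 1 h; 12 (1.0 equiv), AgClO4 (5 mol%), rt, 1 h; then BF3·OEt2 (2 equiv, promoter), −78 to −30 °C; Et3N quench at −30 °C; chromatography
Reagents that add atoms: none
Why: Proposed new method: hydrozirconation puts Zr on the terminal carbon (C3), the AgClO4-generated cationic zirconocene adds the alkyl group 1,2 to the enal (known Grignard-type addition of alkylzirconocenes), and BF3 then ionises the allylic zirconium alkoxide to the E-2-methylallyl cation, which arene carbon C10 (para to a ring oxygen, the only position the tether reaches) captures at C4 in a six-membered chair-like transition state with the C1 methyl pseudoaxial (peri strain with O8) and the new C4 substituent on the opposite face, giving the 1,4-trans (1R,4S) tetralin with the C11=C12 E geometry kept; the closest known reaction type is the intramolecular Friedel–Crafts alkylation of allylic alcohols (cation–arene cyclisation) used for calamenene- and pseudopterosin-type tetralins, the new element being ionisation of the zirconium alkoxide in the same flask.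

Step 7
Reactants: 15 methyl (6S,9R)-6-[(2E,6S)-7-[(tert-butyldimethylsilyl)oxy]-6-methylhept-2-en-2-yl]-2,2,9-trimethyl-6,7,8,9-tetrahydronaphtho[1,2-d][1,3]dioxole-4-carboxylate
Product: 17 methyl (5R,8S)-3,4-dihydroxy-8-[(2S,6S)-7-hydroxy-6-methylheptan-2-yl]-5-methyl-5,6,7,8-tetrahydronaphthalene-2-carboxylate, via saturated silyl ether 16 (not isolated)
Conditions: [Ir(cod)(L)][B(C6H3-3,5-(CF3)2)4] (2 mol%; L = (S)-2-phenyl-8-(di-tert-butylphosphinooxy)-5,6,7,8-tetrahydroquinoline), H2 (50 bar), CH2Cl2, rt; then TFA/H2O (9:1), 0 °C to rt, under argon; NaHCO3/MeOH work-up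
Reagents that add atoms: none
Why: iridium-catalysed asymmetric hydrogenation of an unfunctionalised E-trisubstituted alkene (Pfaltz type) adds H2 under catalyst control to the face that gives 11S (the same topological face as in the reduction of E-tocotrienyl side chains to R-methyl centres), and aqueous TFA then hydrolyses the catechol acetonide and the primary silyl ether without touching the methyl ester or any stereocentre, giving the target 17.

**Compound list**
1 | methyl 2,3-dihydroxybenzoate | COC(=O)c1cccc(O)c1O | starting material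
2 | (E)-but-2-en-1-ol | C/C=C/CO | starting material
3 | methyl 3-[(2E)-but-2-en-1-yloxy]-2-hydroxybenzoate | COC(=O)c1cccc(OC/C=C/C)c1O | intermediate
4 | trans-2-{2-[(2E)-but-2-en-1-yloxy]-6-(methoxycarbonyl)phenoxy}-4,5-diphenyl-1,3-bis(4-methylbenzenesulfonyl)-1,3,2-diazaborolidine (aryloxyborane; a single enantiomer, diazaborolidine stereocentres left unspecified in the SMILES) | COC(=O)c1cccc(OC/C=C/C)c1OB1N(S(=O)(=O)c2ccc(C)cc2)C(c2ccccc2)C(c2ccccc2)N1S(=O)(=O)c1ccc(C)cc1 | intermediate
5 | methyl 4-[(2R)-but-3-en-2-yl]-2,3-dihydroxybenzoate | COC(=O)c1ccc([C@H](C)C=C)c(O)c1O | intermediate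
6 | methyl 7-[(2R)-but-3-en-2-yl]-2,2-dimethyl-1,3-benzodioxole-4-carboxylate | COC(=O)c1ccc([C@H](C)C=C)c2c1OC(C)(C)O2 | intermediate
7 | (R)-3-bromo-2-methylpropan-1-ol | BrC[C@H](C)CO | starting material
8 | allylmagnesium bromide | C=CC[Mg]Br | starting material
9 | bromomagnesium (2S)-2-methylhex-5-en-1-olate (magnesium alkoxide) | C=CCC[C@H](C)CO[Mg]Br | intermediate
10 | tert-butyldimethyl{[(2S)-2-methylhex-5-en-1-yl]oxy}silane | C=CCC[C@H](C)CO[Si](C)(C)C(C)(C)C | intermediate
11 | methacrolein (2-methylprop-2-enal) | CC(=C)C=O | starting material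
12 | (2E,6S)-7-[(tert-butyldimethylsilyl)oxy]-2,6-dimethylhept-2-enal | O=C/C(C)=C/CC[C@H](C)CO[Si](C)(C)C(C)(C)C | intermediate
13 | chlorobis(cyclopentadienyl){(3R)-3-[7-(methoxycarbonyl)-2,2-dimethyl-1,3-benzodioxol-4-yl]butyl}zirconium (alkylzirconocene) | COC(=O)c1ccc([C@H](C)CC[Zr](Cl)(C3C=CC=C3)C3C=CC=C3)c2c1OC(C)(C)O2 | intermediate
14 | chlorobis(cyclopentadienyl)zirconium alkoxide of methyl 7-[(2R,6E,10S)-11-[(tert-butyldimethylsilyl)oxy]-5-hydroxy-6,10-dimethylundec-6-en-2-yl]-2,2-dimethyl-1,3-benzodioxole-4-carboxylate (both C5 epimers) | COC(=O)c1ccc([C@H](C)CCC(O[Zr](Cl)(C3C=CC=C3)C3C=CC=C3)/C(C)=C/CC[C@H](C)CO[Si](C)(C)C(C)(C)C)c2c1OC(C)(C)O2 | intermediate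
15 | methyl (6S,9R)-6-[(2E,6S)-7-[(tert-butyldimethylsilyl)oxy]-6-methylhept-2-en-2-yl]-2,2,9-trimethyl-6,7,8,9-tetrahydronaphtho[1,2-d][1,3]dioxole-4-carboxylate | COC(=O)c1cc2c(c3c1OC(C)(C)O3)[C@H](C)CC[C@H]2/C(C)=C/CC[C@H](C)CO[Si](C)(C)C(C)(C)C | intermediate
16 | methyl (6S,9R)-6-[(2S,6S)-7-[(tert-butyldimethylsilyl)oxy]-6-methylheptan-2-yl]-2,2,9-trimethyl-6,7,8,9-tetrahydronaphtho[1,2-d][1,3]dioxole-4-carboxylate | COC(=O)c1cc2c(c3c1OC(C)(C)O3)[C@H](C)CC[C@H]2[C@@H](C)CCC[C@H](C)CO[Si](C)(C)C(C)(C)C | intermediate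
17 | methyl (5R,8S)-3,4-dihydroxy-8-[(2S,6S)-7-hydroxy-6-methylheptan-2-yl]-5-methyl-5,6,7,8-tetrahydronaphthalene-2-carboxylate | COC(=O)c1cc2c(c(O)c1O)[C@H](C)CC[C@H]2[C@@H](C)CCC[C@H](C)CO | target

**Step count**
Total: 7 steps. Longest linear sequence: 5 steps (1, 2, 3, 6, 7); the side-chain branch is steps 4 and 5.

**Three steps most likely to fail, with fallbacks**

Step 6 is the riskiest. The zirconium alkoxide may not ionise cleanly under BF3, the silyl ether may be partly lost, and the 1,4-trans selectivity is argued by analogy, not known for this substrate. The cis isomer and the diastereomer from the minor enantiomer of 5 are removed at 15. The fallback sets out from 6 and 12 and comes back at 15. Vinylmagnesium bromide adds to 12 (THF, −78 °C) to give the dienol (4E,8S)-9-[(tert-butyldimethylsilyl)oxy]-4,8-dimethylnona-1,4-dien-3-ol F1. Cross-metathesis of its vinyl group with 6 (second-generation Hoveyda–Grubbs catalyst RuCl2(H2IMes)(=CH-C6H4-2-OiPr), CH2Cl2, 40 °C) gives the bis-allylic alcohol methyl 7-[(2R,3E,6E,10S)-11-[(tert-butyldimethylsilyl)oxy]-5-hydroxy-6,10-dimethylundeca-3,6-dien-2-yl]-2,2-dimethyl-1,3-benzodioxole-4-carboxylate F2. Diimide (2-nitrobenzenesulfonylhydrazide, Et3N) reduces only the 1,2-disubstituted C2=C3 alkene and gives the free allylic alcohol methyl 7-[(2R,6E,10S)-11-[(tert-butyldimethylsilyl)oxy]-5-hydroxy-6,10-dimethylundec-6-en-2-yl]-2,2-dimethyl-1,3-benzodioxole-4-carboxylate F3. This isolated alcohol is cyclised with catalytic Bi(OTf)3 in CH2Cl2 at −20 °C to 15. Here the C2–C4 chain is built by metathesis instead of an organometallic addition, and the cation comes from a purified alcohol.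

Step 7 is the second risk. The catalyst must override the adjacent C4 stereocentre, and the sense of induction is taken from an analogy. The fallback sets out from 15 and comes back at 16. Hydroboration with monoisopinocampheylborane (IpcBH2, the enantiomer matched to the required C11 face; THF, −25 °C), then NaBO3 oxidation, gives the alcohol methyl (6S,9R)-6-[(2R,3S,6S)-7-[(tert-butyldimethylsilyl)oxy]-3-hydroxy-6-methylheptan-2-yl]-2,2,9-trimethyl-6,7,8,9-tetrahydronaphtho[1,2-d][1,3]dioxole-4-carboxylate F4; the syn addition to the E-alkene fixes C11 as in 16. With 1,1'-thiocarbonyldiimidazole this gives the thiocarbonylimidazolide methyl (6S,9R)-6-[(2R,3S,6S)-7-[(tert-butyldimethylsilyl)oxy]-3-[(1H-imidazol-1-ylcarbonothioyl)oxy]-6-methylheptan-2-yl]-2,2,9-trimethyl-6,7,8,9-tetrahydronaphtho[1,2-d][1,3]dioxole-4-carboxylate F5. Bu3SnH/AIBN in toluene at 90 °C (Barton–McCombie deoxygenation) then gives 16, which is deprotected with TFA/H2O as in step 7.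

Step 2 is the third risk. The ester carbonyl next to the free phenol may compete for boron and lower rate or ee. The fallback sets out from 1 and comes back at 5. Mitsunobu reaction of 1 with (R)-(E)-pent-3-en-2-ol (PPh3, DIAD, inversion) gives the ether methyl 2-hydroxy-3-{[(2S,3E)-pent-3-en-2-yl]oxy}benzoate F6. Thermal aromatic Claisen rearrangement (N,N-diethylaniline, 180 °C) transfers the stereocentre through a chair transition state and gives methyl 2,3-dihydroxy-4-[(2R,3E)-pent-3-en-2-yl]benzoate F7. Ethenolysis (ethylene, second-generation Grubbs catalyst RuCl2(H2IMes)(PCy3)(=CHPh), CH2Cl2) cuts the propenyl group down to the vinyl group of 5. Chirality now comes from a resolved alcohol and not from a chiral reagent.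

Further compounds
F1 | step 6 | (4E,8S)-9-[(tert-butyldimethylsilyl)oxy]-4,8-dimethylnona-1,4-dien-3-ol | C=CC(O)/C(C)=C/CC[C@H](C)CO[Si](C)(C)C(C)(C)C
F2 | step 6 | methyl 7-[(2R,3E,6E,10S)-11-[(tert-butyldimethylsilyl)oxy]-5-hydroxy-6,10-dimethylundeca-3,6-dien-2-yl]-2,2-dimethyl-1,3-benzodioxole-4-carboxylate | COC(=O)c1ccc([C@H](C)/C=C/C(O)/C(C)=C/CC[C@H](C)CO[Si](C)(C)C(C)(C)C)c2c1OC(C)(C)O2
F3 | step 6 | methyl 7-[(2R,6E,10S)-11-[(tert-butyldimethylsilyl)oxy]-5-hydroxy-6,10-dimethylundec-6-en-2-yl]-2,2-dimethyl-1,3-benzodioxole-4-carboxylate | COC(=O)c1ccc([C@H](C)CCC(O)/C(C)=C/CC[C@H](C)CO[Si](C)(C)C(C)(C)C)c2c1OC(C)(C)O2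
F4 | step 7 | methyl (6S,9R)-6-[(2R,3S,6S)-7-[(tert-butyldimethylsilyl)oxy]-3-hydroxy-6-methylheptan-2-yl]-2,2,9-trimethyl-6,7,8,9-tetrahydronaphtho[1,2-d][1,3]dioxole-4-carboxylate | COC(=O)c1cc2c(c3c1OC(C)(C)O3)[C@H](C)CC[C@H]2[C@@H](C)[C@@H](O)CC[C@H](C)CO[Si](C)(C)C(C)(C)C
F5 | step 7 | methyl (6S,9R)-6-[(2R,3S,6S)-7-[(tert-butyldimethylsilyl)oxy]-3-[(1H-imidazol-1-ylcarbonothioyl)oxy]-6-methylheptan-2-yl]-2,2,9-trimethyl-6,7,8,9-tetrahydronaphtho[1,2-d][1,3]dioxole-4-carboxylate | COC(=O)c1cc2c(c3c1OC(C)(C)O3)[C@H](C)CC[C@H]2[C@@H](C)[C@@H](OC(=S)n1ccnc1)CC[C@H](C)CO[Si](C)(C)C(C)(C)C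
F6 | step 2 | methyl 2-hydroxy-3-{[(2S,3E)-pent-3-en-2-yl]oxy}benzoate | COC(=O)c1cccc(O[C@@H](C)/C=C/C)c1O
F7 | step 2 | methyl 2,3-dihydroxy-4-[(2R,3E)-pent-3-en-2-yl]benzoate | COC(=O)c1ccc([C@H](C)/C=C/C)c(O)c1O
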